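**Retrosynthetic overview**
- The C7 carbinol is traced back to the α-aryloxy aryl ketone; a chelation-controlled hydride reduction relays C8 (R) to C7 (S), giving the erythro pair.
- Key disconnection: the C8–O4' alkyl aryl ether bond, made by a copper-catalysed enantioconvergent coupling of a racemic α-bromo ketone with 4-(3-hydroxypropyl)-2-methoxyphenol; this step sets C8.
- The α-bromo ketone comes from 3,4,5-trimethoxybenzonitrile by ethyl Grignard addition and α-bromination.
- No ring is formed: both benzene rings are bought intact, and no protecting group is used.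

Assumption: 4-(3-hydroxypropyl)-2-methoxyphenol (dihydroconiferyl alcohol) is bought as a catalogue compound; in step 3 whichever of the two equally available ligand enantiomers gives the (R)-ether is taken, as judged by the measured sense of induction.

**Step 1**
Reactants: 1 3,4,5-trimethoxybenzonitrile; 2 ethylmagnesium bromide
Product: 4 1-(3,4,5-trimethoxyphenyl)propan-1-one, via bromomagnesium ketimide 3 (not isolated)
Conditions: EtMgBr (1.5 equiv, 3 M in Et2O), toluene, 0 °C → 60 °C, 4 h; then 2 M aq HCl, 0 °C → rt, 1 h
Reagents that add atoms: water, O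
Why: Grignard addition to a nitrile stops at the anionic N-magnesio ketimine, which resists a second addition, and acid hydrolysis releases the ethyl ketone; no stereocenter is formed.

**Step 2**
Reactants: 4 1-(3,4,5-trimethoxyphenyl)propan-1-one
Product: 5 rac-2-bromo-1-(3,4,5-trimethoxyphenyl)propan-1-one
Conditions: CuBr2 (2.1 equiv), EtOAc/CHCl3 (1:1), reflux, 3 h
Reagents that add atoms: CuBr2, Br[Cu]Br
Why: α-Bromination of an aryl ketone through its enol with CuBr2 is selective for the side chain because the acyl group deactivates the ring; the racemic product is acceptable because step 3 is enantioconvergent.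

**Step 3**
Reactants: 5 rac-2-bromo-1-(3,4,5-trimethoxyphenyl)propan-1-one (1.0 equiv); 6 4-(3-hydroxypropyl)-2-methoxyphenol (1.2 equiv)
Product: 7 (2R)-2-[4-(3-hydroxypropyl)-2-methoxyphenoxy]-1-(3,4,5-trimethoxyphenyl)propan-1-one
Conditions: Cu(MeCN)4PF6 (10 mol%), Ph-BOX = 2,2'-(propane-2,2-diyl)bis(4-phenyl-4,5-dihydro-1,3-oxazole) (12 mol%, enantiomer giving (R)-7), powdered K3PO4 (1.5 equiv), toluene/2-MeTHF (4:1), −10 °C, Ar, 24 h
Reagents that add atoms: none
Why: Proposed new method: copper-catalysed enantioconvergent C–O coupling of a racemic secondary α-bromo aryl ketone with a phenol; the chiral bis(oxazoline) monovalent copper phenoxide (formed only at the phenol, pKa about 10, not at the aliphatic OH, pKa about 16) abstracts bromine from either enantiomer of 5, as in atom-transfer radical initiation, to give a planar α-keto radical that has lost the stereochemical information of 5; the radical is captured by the divalent copper phenoxide, and enantio-determining C–O reductive elimination from the trivalent copper intermediate inside the ligand pocket delivers (R)-7, so C8 is set by the catalyst, while the insoluble weak base, low-polarity medium and −10 °C are chosen to keep free phenoxide too low for the racemic SN2 background and for enolisation of 7; the closest known reaction type is the copper-catalysed enantioconvergent radical substitution of racemic α-halo amides by nitrogen and oxygen nucleophiles, which has not been shown for α-bromo ketones.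

**Step 4**
Reactants: 7 (2R)-2-[4-(3-hydroxypropyl)-2-methoxyphenoxy]-1-(3,4,5-trimethoxyphenyl)propan-1-one
Product: 8 (1S,2R)-2-[4-(3-hydroxypropyl)-2-methoxyphenoxy]-1-(3,4,5-trimethoxyphenyl)propan-1-ol (CID70695433)
Conditions: Zn(BH4)2 (1.5 equiv, stock solution in Et2O), Et2O/CH2Cl2, −40 °C → 0 °C; sat. aq NH4Cl
Reagents that add atoms: none
Why: Cram-chelate (chelation-controlled) hydride reduction: Zn2+ bridges the carbonyl oxygen and the α-aryloxy oxygen (assisted by the neighbouring OMe), so hydride attacks the carbonyl face on the side of the C8 hydrogen and gives the erythro (7S,8R) alcohol, and the non-basic conditions leave C8 untouched.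

**Compound list**
1 | 3,4,5-trimethoxybenzonitrile | N#Cc1cc(OC)c(OC)c(OC)c1 | starting material
2 | ethylmagnesium bromide | CC[Mg]Br | starting material
3 | bromomagnesium ketimide, the N-bromomagnesio imine of 1-(3,4,5-trimethoxyphenyl)propan-1-one | CCC(=N[Mg]Br)c1cc(OC)c(OC)c(OC)c1 | intermediate
4 | 1-(3,4,5-trimethoxyphenyl)propan-1-one | CCC(=O)c1cc(OC)c(OC)c(OC)c1 | intermediate
5 | rac-2-bromo-1-(3,4,5-trimethoxyphenyl)propan-1-one | CC(Br)C(=O)c1cc(OC)c(OC)c(OC)c1 | intermediate
6 | 4-(3-hydroxypropyl)-2-methoxyphenol (dihydroconiferyl alcohol) | COc1cc(CCCO)ccc1O | starting material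
7 | (2R)-2-[4-(3-hydroxypropyl)-2-methoxyphenoxy]-1-(3,4,5-trimethoxyphenyl)propan-1-one | COc1cc(CCCO)ccc1O[C@H](C)C(=O)c1cc(OC)c(OC)c(OC)c1 | intermediate
8 | (1S,2R)-2-[4-(3-hydroxypropyl)-2-methoxyphenoxy]-1-(3,4,5-trimethoxyphenyl)propan-1-ol, erythro | COc1cc(CCCO)ccc1O[C@H](C)[C@@H](O)c1cc(OC)c(OC)c(OC)c1 | target

**Step count and risks**
Total step count: 4. Longest linear sequence: 4 steps (1 → 4 → 5 → 7 → 8).

Steps most likely to fail:

1. Step 3 (proposed new coupling). Likely failure modes are a racemic SN2 background (checked by a blank without copper), erosion of ee in 7 by enolisation (followed by chiral HPLC against conversion), and hydrodebromination back to 4 or elimination to the enone. The fallback uses known chemistry, sets out from 6 and comes back at 7, taking C8 from the lactate chiral pool instead of from catalysis. Phenol 6 is O-alkylated with commercial ethyl (S)-2-(tosyloxy)propanoate (K2CO3, MeCN, 60 °C; SN2 with inversion, only the phenoxide reacts) to give ethyl (2R)-2-[4-(3-hydroxypropyl)-2-methoxyphenoxy]propanoate F1. MeNH(OMe)·HCl with i-PrMgCl (THF, −20 °C, one extra equivalent for the free OH) converts it into the Weinreb amide (2R)-2-[4-(3-hydroxypropyl)-2-methoxyphenoxy]-N-methoxy-N-methylpropanamide F2. Commercial 3,4,5-trimethoxyphenylmagnesium bromide (2.5 equiv, THF, −20 → 0 °C) then gives ketone 7, and the route resumes at step 4.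

2. Step 4 (erythro selectivity). An aryloxy group is a weaker chelator than an alkoxy group, so the erythro:threo ratio may be modest; it is read from J(H7,H8), about 3–4 Hz for erythro and about 8 Hz for threo. The fallback sets out from 7 and comes back at 8 by an inversion strategy. Ketone 7 is reduced under non-chelating Felkin–Anh control with LiBH(s-Bu)3 (THF, −78 °C) to the threo alcohol (1R,2R)-2-[4-(3-hydroxypropyl)-2-methoxyphenoxy]-1-(3,4,5-trimethoxyphenyl)propan-1-ol F3. A Mitsunobu reaction with 4-nitrobenzoic acid (PPh3, DIAD, THF, 0 °C) inverts C7 and also esterifies the primary OH, giving (1S,2R)-2-{2-methoxy-4-[3-(4-nitrobenzoyloxy)propyl]phenoxy}-1-(3,4,5-trimethoxyphenyl)propyl 4-nitrobenzoate F4. K2CO3 in MeOH at rt removes both esters to give 8.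

3. Step 2 (α-bromination). Ring bromination of the electron-rich arene or dibromination could compete. The fallback sets out from 4 and comes back at 5. Ketone 4 is converted into its silyl enol ether (Z)-trimethyl{[1-(3,4,5-trimethoxyphenyl)prop-1-en-1-yl]oxy}silane F5 (TMSOTf, Et3N, CH2Cl2, 0 °C), which is brominated with NBS (THF, −78 °C) to give 5; the pre-formed enol ether reacts much faster than the ring.

**Further compounds**
F1 | step 3 | ethyl (2R)-2-[4-(3-hydroxypropyl)-2-methoxyphenoxy]propanoate | COc1cc(CCCO)ccc1O[C@H](C)C(=O)OCC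
F2 | step 3 | (2R)-2-[4-(3-hydroxypropyl)-2-methoxyphenoxy]-N-methoxy-N-methylpropanamide | COc1cc(CCCO)ccc1O[C@H](C)C(=O)N(C)OC
F3 | step 4 | (1R,2R)-2-[4-(3-hydroxypropyl)-2-methoxyphenoxy]-1-(3,4,5-trimethoxyphenyl)propan-1-ol | COc1cc(CCCO)ccc1O[C@H](C)[C@H](O)c1cc(OC)c(OC)c(OC)c1
F4 | step 4 | (1S,2R)-2-{2-methoxy-4-[3-(4-nitrobenzoyloxy)propyl]phenoxy}-1-(3,4,5-trimethoxyphenyl)propyl 4-nitrobenzoate | COc1cc(CCCOC(=O)c2ccc(cc2)[N+](=O)[O-])ccc1O[C@H](C)[C@@H](OC(=O)c3ccc(cc3)[N+](=O)[O-])c4cc(OC)c(OC)c(OC)c4
F5 | step 2 | (Z)-trimethyl{[1-(3,4,5-trimethoxyphenyl)prop-1-en-1-yl]oxy}silane | C/C=C(\O[Si](C)(C)C)c1cc(OC)c(OC)c(OC)c1
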